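Amounts are the easy way in: pick one amount of target and ask how long each run takes to reach it. You asked for a quick number and guessed a half order in reagent, and this comparison tests that guess.

| flask | substrate | reagent | free catalyst | time |
|---|---|---|---|---|
| east | 0.150 M | 0.375 M | 0.00750 M |  |
| south-west | 0.0750 M | 0.300 M | 0.00750 M |  |
| north-west | 0.150 M | 0.375 M | 0.0110 M |  |
| south | 0.150 M | 0.560 M | 0.00750 M |  |
| west | 0.450 M | 0.375 M | 0.00250 M | 12 min |

| run | time / min | [target] / M |
|---|---|---|
| east run | 2.0 | 0.0126 |
| east run | 4.0 | 0.0278 |
| east run | 6.0 | 0.0395 |
| east run | 8.0 | 0.0512 |
| east run | 10 | 0.0576 |
| east run | 12 | 0.0638 |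
| south-west run | 2.0 | 0.0094 |
| south-west run | 4.0 | 0.0177 |
| south-west run | 6.0 | 0.0264 |
| south-west run | 8.0 | 0.0330 |
| south-west run | 10 | 0.0388 |
| south-west run | 12 | 0.0424 |
| north-west run | 2.0 | 0.0202 |
| north-west run | 4.0 | 0.0382 |
| north-west run | 6.0 | 0.0568 |
| north-west run | 8.0 | 0.0679 |
| north-west run | 10 | 0.0772 |
| north-west run | 12 | 0.0842 |
| south run | 2.0 | 0.0170 |
| south run | 4.0 | 0.0329 |
| south run | 6.0 | 0.0450 |
| south run | 8.0 | 0.0566 |
| south run | 10 | 0.0636 |
| south run | 12 | 0.0701 |

(each reading ± 8 × 10⁻⁴ M)

- Overall: substrate + reagent -> target, with free catalyst as catalyst.
- Constant volume, constant temperature.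
- The analysis sees a species whether free or bound.
- "The second partner" is reagent.
- An order is taken over about fifteen percent of the charge, up and down.

- how the opening rate goes with [substrate] round the charge of the east run: the exponent of the rate at two percent of substrate gone to target (one fixed amount of target, the same in the runs compared)
- how the opening rate goes with [reagent] round the charge of the east run: the exponent of the rate at two percent of substrate gone to target
- target in the west run at 12 min, as a share of the substrate charged

1. The east run holds 0.0278 M of target at 4.0 min. Read along a straight line between its first two readings, the south run gets there at 3.36 min.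

2. Dividing the first time by the second gives 1.19. Call this the pace: the time the east run needs for an amount of target, divided by the time the other run needs for the same amount. It is also the ratio of their mean rates up to that amount.

3. Now see how the comparison drifts. At the east run's last reading, 0.0638 M, the south run's pace reads 1.19, about the same as before. So I carry it back to the opening.

4. The south run has 1.49 times the east run's reagent, with equal substrate and free catalyst. My reading of the reagent order, taken across that whole step from the east charge to the south charge, is therefore ln(pace)/ln(reagent ratio) = 0.436. Your 0.5 would need a pace of 1.22, which stands 2.60% above this reading. The scatter of the east run's reading at 4.0 min is 2.88% of that reading, so this one comparison does not tell the two apart.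

5. The forecast gives 0.32 for substrate, 0.55 for reagent and 6.7% for the west run, and says of that last number: “This extrapolates beyond the tested substrate range.” Its reagent exponent stands above my reading. For substrate and the west run I have no reckoning of my own and take its numbers.

The simulation gives 0.34 for substrate, 0.44 for reagent and 6.93% for the west run, which is 0.0312 M of target, from these steps:

    free catalyst + substrate → loaded catalyst + by-product (23.22 M⁻¹ min⁻¹)
    loaded catalyst + reagent → target + free catalyst (7.680 M⁻¹ min⁻¹)
    2 substrate → homo dimer (0.5232 M⁻¹ min⁻¹)
    free catalyst + substrate ⇌ idle catalyst-substrate complex, settled at all times (5.260 M⁻¹)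

With two percent of the east run's substrate turned, the south run's rate is 1.2 times the east run's. On the north-west run, the pace at its 4.0 min reading of 0.0382 M reads 1.44, and its rate ratio at that two percent is 1.4. Along a straight line between its readings, the east run reaches the west run's final amount at 4.58 min, so the west run's pace over its 12 min reads 0.382.

The numbers in the tables were generated by integration for substances that don't exist.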